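## Retrosynthetic overview
1. Remove the acetate to give the C13 alcohol (eupalmerin). All other atoms come from one acyclic seco-chain.
2. Key step: cut C1–C14 and O–C16 together, giving an unprotected α-hydroxy aldehyde / (Z)-2-(bromomethyl)enoate. One aqueous In(0) macro-Barbier/lactonisation then closes the 14-ring and the γ-lactone, creates the exo-methylene, and sets C1 and C14 with the epoxide already in place. This replaces the usual plan of remote RCM/HWE ring closure, stepwise lactone building, α-methylenation and late epoxidation.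
3. Cut the seco-chain at C8–C9 (B-alkyl Suzuki). The East C9–C14 iodide comes from (S)-citronellal (C12) and L-proline aminoxylation (C13). The West piece is a C1–C8/C15–C17 vinyl iodide.
4. The West piece comes from two pent-3-yn-1-ol units, joined by iterated hydrozirconation–iodination/Suzuki coupling to set both E-trisubstituted alkenes. Methyl propiolate supplies C15–C17, and Shi epoxidation is run while C7=C8 is still masked as a vinyl iodide.
5. Ring order: oxirane first, then the 14-membered carbocycle and γ-lactone together in the penultimate step.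

Assumption: cembrane numbering is used (C1 lactone β-CH, C14 lactone O–CH, C13 OAc, C12 CHMe, C7=C8, C3–C4 epoxide, C15–C17 acrylate unit). The SMILES reads as (1S,3R,4R,7E,12S,13R,14R), with a cis-fused lactone and an E-derived epoxide.

## Route

**Step 1**
Reactants: 1, pent-3-yn-1-ol
Product: 2, (E)-4-iodopent-3-en-1-ol (C1–C4 + C18)
Conditions: Cp2Zr(H)Cl (2.5 equiv), THF, rt→40 °C; I2, 0 °C
Reagents that add atoms: iodine, II
Why: Syn-hydrozirconation (Schwartz) with excess reagent equilibrates Zr to the less hindered methyl-bearing carbon, and iodinolysis with retention gives the (E)-2-iodoalkene that fixes the C3=C4 geometry.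

**Step 2**
Reactants: 1, pent-3-yn-1-ol
Product: 3, 5-iodopent-2-yne (C5–C8 + C19)
Conditions: I2, PPh3, imidazole, CH2Cl2, 0 °C
Reagents that add atoms: iodine, II
Why: Appel-type iodination (SN2 on the alkoxyphosphonium) of a primary alcohol, with the internal alkyne inert.

**Step 3**
Reactants: 3, 5-iodopent-2-yne; 2, (E)-4-iodopent-3-en-1-ol
Product: 4, (E)-4-methylnon-3-en-7-yn-1-ol
Conditions: 3, t-BuLi (2.1 equiv), Et2O, −78 °C; B-MeO-9-BBN, THF, →rt; then 2, Pd(dppf)Cl2 (5 mol %), K3PO4 (3 M aq), DMF, rt
Reagents that add atoms: none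
Why: B-alkyl Suzuki–Miyaura coupling (Li–I exchange, borinate formation, sp3–sp2 coupling) proceeds with retention at the vinyl iodide, giving E-C3=C4 and tolerating the free OH and the alkyne.

**Step 4**
Reactants: 4
Product: 5, (3E,7E)-8-iodo-4-methylnona-3,7-dien-1-ol
Conditions: Cp2Zr(H)Cl (3 equiv), THF, rt→40 °C; I2, 0 °C
Reagents that add atoms: iodine, II
Why: This is the same regio-equilibrated syn-hydrozirconation/iodination as step 1, in which the alkyne reacts far faster than the trisubstituted alkene and the (E)-iodide pre-sets the C7=C8 geometry.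

**Step 5**
Reactants: 5
Product: 6, (3E,7E)-8-iodo-4-methylnona-3,7-dienal
Conditions: DMP, NaHCO3, CH2Cl2, 0 °C (used crude)
Reagents that add atoms: none
Why: Buffered Dess–Martin oxidation gives the β,γ-unsaturated aldehyde without base-induced conjugation.

**Step 6**
Reactants: 6; 7, methyl propiolate
Product: 8, methyl (5E,9E)-3-hydroxy-10-iodo-6-methyl-2-methylideneundeca-5,9-dienoate (racemic carbinol, C1)
Conditions: DIBAL-H, NMO (or HMPA), THF, 0 °C, then 7; then 6, 0 °C→rt
Reagents that add atoms: methyl propiolate, C#CC(=O)OC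
Why: Vinylalumination (an amine-free Morita–Baylis–Hillman equivalent) adds the α-(methoxycarbonyl)vinylalane 1,2 to the aldehyde faster than the aldehyde enolises, and the new carbinol centre is erased in step 13.

**Step 7**
Reactants: 8
Product: 9, methyl 3-hydroxy-4-{(2R,3R)-3-[(E)-4-iodopent-3-en-1-yl]-3-methyloxiran-2-yl}-2-methylidenebutanoate (about 1:1 at the carbinol)
Conditions: D-fructose-derived Shi ketone (30 mol %), Oxone, K2CO3, Bu4NHSO4, MeCN/DMM–buffer (pH 10.5), 0 °C
Reagents that add atoms: potassium peroxymonosulfate (Oxone), [K+].[O-]S(=O)(=O)OO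
Why: In the Shi asymmetric epoxidation (chiral dioxirane, spiro TS) the D-fructose ketone gives the (R,R)-epoxide of an E-trisubstituted alkene, setting C3 and C4, and only C3=C4 is electron-rich because the vinyl iodide and acrylate are deactivated.

**Step 8**
Reactants: 10, (S)-citronellal
Product: 11, (2R,3S)-3,7-dimethyloct-6-ene-1,2-diol (C14, C13, C12)
Conditions: L-proline (20 mol %), PhNO, CHCl3, 4 °C; NaBH4, EtOH, 0 °C; CuSO4·5H2O (30 mol %), MeOH, rt
Reagents that add atoms: nitrosobenzene (only O is kept), O=Nc1ccccc1
Why: Proline-catalysed α-aminoxylation (enamine catalysis) followed by reduction and N–O cleavage sets C13 as R under L-proline catalyst control, while C12 (S) comes unchanged from the chiral pool.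

**Step 9**
Reactants: 11
Product: 12, (2R,3S)-3,7-dimethyl-1,2-bis(triethylsilyloxy)oct-6-ene
Conditions: TESCl, imidazole, DMAP (cat.), CH2Cl2, 0 °C→rt
Reagents that add atoms: chlorotriethylsilane, CC[Si](Cl)(CC)CC
Why: Standard bis-silylation, with TES chosen so that the primary ether can later be oxidised directly and the secondary one removed by weak acid.

**Step 10**
Reactants: 12
Product: 13, (4S,5R)-4-methyl-5,6-bis(triethylsilyloxy)hexan-1-ol
Conditions: O3, CH2Cl2, −78 °C; NaBH4, EtOH, −78→0 °C
Reagents that add atoms: ozone, [O-][O+]=O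
Why: Ozonolysis with reductive work-up cleaves the only alkene (acetone is lost), leaving C9 as a primary alcohol.

**Step 11**
Reactants: 13
Product: 14, (2R,3S)-6-iodo-3-methyl-1,2-bis(triethylsilyloxy)hexane
Conditions: I2, PPh3, imidazole, CH2Cl2, 0 °C
Reagents that add atoms: iodine, II
Why: Appel-type iodination under imidazole buffering, which the TES ethers survive.

**Step 12**
Reactants: 14; 9
Product: 15, methyl 3-hydroxy-2-methylidene-4-[(2R,3R)-3-methyl-3-{(3E,8S,9R)-4,8-dimethyl-9,10-bis(triethylsilyloxy)dec-3-en-1-yl}oxiran-2-yl]butanoate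
Conditions: 14 (1.3 equiv), t-BuLi, Et2O, −78 °C; B-MeO-9-BBN, THF, →rt; then 9, Pd(dppf)Cl2, AsPh3, Cs2CO3, DMF/H2O, rt
Reagents that add atoms: none
Why: B-alkyl Suzuki–Miyaura coupling forms C8–C9 with retention to give E-C7=C8, under mild basic conditions that spare the epoxide, the ester and the unactivated allylic OH.

**Step 13**
Reactants: 15
Product: 16, methyl (Z)-2-(bromomethyl)-4-[(2R,3R)-3-methyl-3-{(3E,8S,9R)-4,8-dimethyl-9,10-bis(triethylsilyloxy)dec-3-en-1-yl}oxiran-2-yl]but-2-enoate
Conditions: NBS/Me2S (pre-mixed), CH2Cl2, −20→0 °C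
Reagents that add atoms: N-bromosuccinimide, O=C1CCC(=O)N1Br
Why: Corey–Kim-type SN2′ bromination of the Baylis–Hillman alcohol converges both carbinol epimers to the (Z)-allylic bromide under neutral conditions that spare the epoxide, the TES ethers and C7=C8.

**Step 14**
Reactants: 16
Product: 17, the C14 aldehyde: methyl (Z)-2-(bromomethyl)-4-[(2R,3R)-3-methyl-3-{(3E,8S,9R)-4,8-dimethyl-10-oxo-9-(triethylsilyloxy)dec-3-en-1-yl}oxiran-2-yl]but-2-enoate
Conditions: (COCl)2, DMSO, CH2Cl2, −78→−35 °C; i-Pr2NEt, −78→−10 °C
Reagents that add atoms: none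
Why: In this Swern oxidation of a silyl ether, the chlorosulfonium salt desilylates and oxidises only the primary TES ether, and the hindered base at low temperature avoids quaternising the allylic bromide or epimerising C13.

**Step 15**
Reactants: 17
Product: 18, seco α-hydroxy aldehyde (same as 17 but with 9-hydroxy-10-oxo; used crude)
Conditions: AcOH/THF/H2O (3:1:1), 0 °C→rt
Reagents that add atoms: none
Why: Weak-acid solvolysis removes the labile α-TES ether without amine or fluoride, which would attack the bromide, and at an acidity the trisubstituted epoxide tolerates.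

**Step 16 (key step)**
Reactants: 18
Product: 19, eupalmerin (13-O-deacetyl target; 1S,3R,4R,7E,12S,13R,14R)
Conditions: In powder (6 equiv), THF/H2O (1:1), 18 added over 12 h (final about 1 mM), rt; work-up; PPTS (10 mol %), CH2Cl2, rt
Reagents that add atoms: none
Why: Proposed new method: In(0) inserts to give the geometry-retaining, ester-coordinated (Z)-allylindium, In(III) chelates the aldehyde O and the free C13-OH (Cram chelate) so that attack anti to C12 gives 13,14-syn (14R), the chair SE2′ transition state of the Z-allyl unit gives 1,14-syn (1S), and 5-exo lactonisation then gives the cis-fused α-methylene lactone; the closest known reactions are syn,syn-selective intermolecular In/H2O Barbier couplings of (Z)-2-(bromomethyl)alk-2-enoates with unprotected α-hydroxy aldehydes, intramolecular In-Barbier closures of 5–7-membered rings, and Cr/Zn macro-Barbier closures of 10-membered germacranolides.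

**Step 17**
Reactants: 19
Product: 20, eupalmerin acetate (target)
Conditions: Ac2O, pyridine, DMAP (cat.), CH2Cl2, 0 °C→rt
Reagents that add atoms: acetic anhydride, CC(=O)OC(C)=O
Why: Standard acylation of the only free hydroxyl (C13), with retention and with the epoxide and methylene lactone unaffected.

## Compound list
1 | pent-3-yn-1-ol | CC#CCCO | starting material
2 | (E)-4-iodopent-3-en-1-ol | C/C(I)=C\CCO | intermediate
3 | 5-iodopent-2-yne | CC#CCCI | intermediate
4 | (E)-4-methylnon-3-en-7-yn-1-ol | CC#CCC/C(C)=C/CCO | intermediate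
5 | (3E,7E)-8-iodo-4-methylnona-3,7-dien-1-ol | C/C(I)=C\CC/C(C)=C/CCO | intermediate
6 | (3E,7E)-8-iodo-4-methylnona-3,7-dienal | C/C(I)=C\CC/C(C)=C/CC=O | intermediate
7 | methyl propiolate | C#CC(=O)OC | starting material
8 | Baylis–Hillman-type alcohol (racemic carbinol) | C/C(I)=C\CC/C(C)=C/CC(O)C(=C)C(=O)OC | intermediate
9 | (3R,4R)-epoxy vinyl iodide (carbinol epimers) | C/C(I)=C\CC[C@@]1(C)O[C@@H]1CC(O)C(=C)C(=O)OC | intermediate
10 | (S)-citronellal | O=CC[C@@H](C)CCC=C(C)C | starting material
11 | (2R,3S)-3,7-dimethyloct-6-ene-1,2-diol | OC[C@H](O)[C@@H](C)CCC=C(C)C | intermediate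
12 | bis-TES ether of 11 | CC[Si](CC)(CC)OC[C@H](O[Si](CC)(CC)CC)[C@@H](C)CCC=C(C)C | intermediate
13 | (4S,5R)-4-methyl-5,6-bis(TESO)hexan-1-ol | CC[Si](CC)(CC)OC[C@H](O[Si](CC)(CC)CC)[C@@H](C)CCCO | intermediate
14 | (2R,3S)-6-iodo-3-methyl-1,2-bis(TESO)hexane | CC[Si](CC)(CC)OC[C@H](O[Si](CC)(CC)CC)[C@@H](C)CCCI | intermediate
15 | coupled C1–C17 chain, Baylis–Hillman alcohol | CC[Si](CC)(CC)OC[C@H](O[Si](CC)(CC)CC)[C@@H](C)CCC/C(C)=C/CC[C@@]1(C)O[C@@H]1CC(O)C(=C)C(=O)OC | intermediate
16 | (Z)-allylic bromide | CC[Si](CC)(CC)OC[C@H](O[Si](CC)(CC)CC)[C@@H](C)CCC/C(C)=C/CC[C@@]1(C)O[C@@H]1C/C=C(\CBr)C(=O)OC | intermediate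
17 | α-TESO aldehyde | O=C[C@H](O[Si](CC)(CC)CC)[C@@H](C)CCC/C(C)=C/CC[C@@]1(C)O[C@@H]1C/C=C(\CBr)C(=O)OC | intermediate
18 | seco α-hydroxy aldehyde / allylic bromide | O=C[C@H](O)[C@@H](C)CCC/C(C)=C/CC[C@@]1(C)O[C@@H]1C/C=C(\CBr)C(=O)OC | intermediate
19 | eupalmerin (13-OH) | C=C1C(=O)O[C@H]2[C@H](O)[C@@H](C)CCC/C(C)=C/CC[C@@]3(C)O[C@@H]3C[C@@H]12 | intermediate
20 | eupalmerin acetate | C=C1C(=O)O[C@H]2[C@H](OC(C)=O)[C@@H](C)CCC/C(C)=C/CC[C@@]3(C)O[C@@H]3C[C@@H]12 | target

## Summary
Total steps: 17. Longest linear sequence: 12 (steps 1, 3, 4, 5, 6, 7, 12, 13, 14, 15, 16, 17, starting from pent-3-yn-1-ol).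

Steps most likely to fail:
1. **Step 16.** The risks are slow 14-ring closure against protonolysis or oligomerisation of the allylindium, the diastereomer ratio, and epoxide opening by In(III) or PPTS. Fallback: reverse the ring order.
   - Run the In/H2O Barbier–lactonisation intermolecularly between the bromide made from 9 (vinyl iodide kept) and (2R,3S)-2-hydroxy-6-iodo-3-methylhexanal (made from 14), then acetylate.
   - Close the macrocycle at C8–C9 by an intramolecular alkyl-iodide/vinyl-iodide coupling (Zn insertion/Negishi, or Ni reductive cross-electrophile coupling).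
2. **Steps 14–15.** The free α-hydroxy aldehyde has to be unmasked next to an allylic bromide and an epoxide. Fallback: avoid the free hydroxy aldehyde altogether.
   - Use D-proline in step 8 to enter the 13-epi series.
   - Cyclise the α-TESO aldehyde under Felkin–Anh (non-chelate) control, which gives 13,14-anti and still (1S,14R).
   - Desilylate and install the acetate with inversion at C13 by a Mitsunobu reaction with AcOH.
3. **Step 6.** The vinylalane addition may lose out to enolisation or conjugation of the β,γ-unsaturated aldehyde. Fallback: form C1–C2 instead of C1–C15.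
   - Build the one-carbon-shorter allylic bromide using (E)-3-iodobut-2-en-1-ol in place of 2.
   - Couple it with methyl propiolate under Cu(I) to give the skipped enynoate.
   - Carry out hydroalumination with a formaldehyde trap to give the 2-(hydroxymethyl)enoate, then brominate.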